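**Retrosynthetic overview** (benzofuran numbering; ring A = the dihydrobenzofuran that carries the styryl group, atoms O1, C2, C3, C3a, C4–C7, C7a; ring B = the other dihydrobenzofuran, primed atoms)
1. Target ⇐ methanolysis of its heptapivalate ⇐ Mizoroki–Heck styrylation at C4 of a 4-bromo ring A.
2. Ring A ⇐ insertion of a 3-bromo-5-(pivaloyloxy)aryne (C7a≡C3a, Br on C4) into the C3–O bond of an enantiopure trans-1,2-diaryl epoxide: O1–C7a and C3–C3a form together, while O1–C2 and C2–C3 arrive with the epoxide.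
3. Enabling feature: O1 and C3 sit on the adjacent benzo carbons C7a and C3a (an aryne pair) next to C4, where a bromine steers the addition and later becomes the styryl group; C3 is benzylic to the benzo ring of ring B and para to its ether oxygen O1′ (stabilised cation), and the C2 aryl group is switched off as a pivalate.
4. Epoxide ⇐ Shi epoxidation of an E-stilbene ⇐ Mizoroki–Heck reaction of the 5′-bromide of ring B with 4-vinylphenyl pivalate.
5. Ring order: the furan ring of ring B first (C2′–C3′ by rhodium-carbene C–H insertion, then BBr3 demethylation with C2′ epimerisation to trans, then pivaloylation), the furan ring of ring A second; both benzo rings are bought in (5-bromo-o-vanillin, 2,6-dibromohydroquinone).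

Key step: step 13

Remark on the target: the SMILES is read as (2S,3S) in ring A and (2R,3R) in ring B, both rings trans, with an E alkene.
Remark on step 5: Rh2(R-PTAD)4 is assumed to give the (3R) series; if the sense of induction is the opposite, Rh2(S-PTAD)4 is used with no other change.

**Route**

Step 1
Reactants: 1 5-bromo-2-hydroxy-3-methoxybenzaldehyde; 2 4-methoxybenzyl chloride
Product: 3 5-bromo-3-methoxy-2-[(4-methoxybenzyl)oxy]benzaldehyde
Conditions: K2CO3, KI (cat.), DMF, 60 °C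
Reagents that add atoms: none
Why: Williamson ether synthesis on the only phenol; the benzylic CH2 is the later C2′ and its aryl group the later C2′ aryl group.

Step 2
Reactants: 3 5-bromo-3-methoxy-2-[(4-methoxybenzyl)oxy]benzaldehyde; 4 3,5-dimethoxyphenylmagnesium chloride (THF solution)
Product: 5 (±)-{5-bromo-3-methoxy-2-[(4-methoxybenzyl)oxy]phenyl}(3,5-dimethoxyphenyl)methanol
Conditions: THF, −20 → 0 °C; aq. NH4Cl
Reagents that add atoms: none
Why: Grignard addition to the aldehyde is faster than bromine–magnesium exchange; the racemic carbinol centre is removed in step 3.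

Step 3
Reactants: 5 (±)-{5-bromo-3-methoxy-2-[(4-methoxybenzyl)oxy]phenyl}(3,5-dimethoxyphenyl)methanol
Product: 6 {5-bromo-3-methoxy-2-[(4-methoxybenzyl)oxy]phenyl}(3,5-dimethoxyphenyl)methanone
Conditions: MnO2 (activated, excess), CH2Cl2, rt
Reagents that add atoms: none
Why: MnO2 oxidation of a doubly benzylic alcohol, which leaves the benzyl ether and the aryl bromide untouched.

Step 4
Reactants: 6 {5-bromo-3-methoxy-2-[(4-methoxybenzyl)oxy]phenyl}(3,5-dimethoxyphenyl)methanone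
Product: 7 hydrazone of 6 (E/Z mixture)
Conditions: N2H4·H2O (excess), AcOH (cat.), EtOH, 80 °C
Reagents that add atoms: hydrazine, NN
Why: hydrazone condensation; the C=N geometry is irrelevant because both isomers give the same diazo compound.

Step 5
Reactants: 7 hydrazone of 6
Product: 9 (2S,3R)-5-bromo-3-(3,5-dimethoxyphenyl)-7-methoxy-2-(4-methoxyphenyl)-2,3-dihydrobenzofuran (cis), via diaryldiazomethane 8 (not isolated)
Conditions: MnO2, CH2Cl2, 0 °C, filter; then Rh2(R-PTAD)4 (dirhodium tetrakis[(R)-(1-adamantyl)(N-phthalimido)acetate], 1 mol %), CH2Cl2, 0 °C → rt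
Reagents that add atoms: none
Why: hydrazone dehydrogenation followed by dirhodium-catalysed intramolecular 1,5 C–H insertion of the donor/donor carbene into the benzylic ether CH2 closes the furan ring of ring B (C2′–C3′); the chiral carboxylate ligands set C3′ (R), and the concerted insertion should give mainly the cis C2′ isomer, which does not matter because step 6 equilibrates C2′.

Step 6
Reactants: 9 (2S,3R)-5-bromo-3-(3,5-dimethoxyphenyl)-7-methoxy-2-(4-methoxyphenyl)-2,3-dihydrobenzofuran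
Product: 10 5-[(2R,3R)-5-bromo-7-hydroxy-2-(4-hydroxyphenyl)-2,3-dihydrobenzofuran-3-yl]benzene-1,3-diol (trans)
Conditions: BBr3 (10 equiv), CH2Cl2, −78 °C → rt; ice, aq. NaHCO3
Reagents that add atoms: none
Why: Lewis-acid cleavage of the four aryl methyl ethers; the same medium reversibly ionises the C2′–O1′ bond (4-oxybenzylic cation), so C2′ should settle in the more stable trans arrangement while C3′, set in step 5, is untouched (stereoconvergent at C2′).

Step 7
Reactants: 10 5-[(2R,3R)-5-bromo-7-hydroxy-2-(4-hydroxyphenyl)-2,3-dihydrobenzofuran-3-yl]benzene-1,3-diol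
Product: 11 (2R,3R)-5-bromo-3-[3,5-bis(pivaloyloxy)phenyl]-2-[4-(pivaloyloxy)phenyl]-2,3-dihydrobenzofuran-7-yl pivalate
Conditions: PivCl, Et3N, DMAP (cat.), CH2Cl2, 0 °C → rt
Reagents that add atoms: pivaloyl chloride, CC(C)(C)C(Cl)=O
Why: DMAP-catalysed acylation; pivalates should survive the pH 10.5 epoxidation, fluoride and the palladium/amine steps, they damp the phenol rings, and all come off together in step 15.

Step 8
Reactants: 12 4-acetoxystyrene
Product: 14 4-vinylphenyl pivalate, via potassium 4-vinylphenoxide 13 (not isolated)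
Conditions: KOH (2.2 equiv), THF/H2O, 0 °C; then PivCl, Bu4NBr (cat.), CH2Cl2, 0 °C → rt
Reagents that add atoms: pivaloyl chloride, CC(C)(C)C(Cl)=O
Why: saponification and Schotten–Baumann acylation in one flask avoid isolating the polymerisable 4-vinylphenol.

Step 9
Reactants: 11 (2R,3R)-5-bromo-3-[3,5-bis(pivaloyloxy)phenyl]-2-[4-(pivaloyloxy)phenyl]-2,3-dihydrobenzofuran-7-yl pivalate; 14 4-vinylphenyl pivalate
Product: 15 (2R,3R)-3-[3,5-bis(pivaloyloxy)phenyl]-2-[4-(pivaloyloxy)phenyl]-5-{(E)-2-[4-(pivaloyloxy)phenyl]ethenyl}-2,3-dihydrobenzofuran-7-yl pivalate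
Conditions: Pd2(dba)3 (2.5 mol %), [HP(t-Bu)3]BF4 (10 mol %), Cy2NMe, 1,4-dioxane, 80 °C
Reagents that add atoms: none
Why: Mizoroki–Heck reaction; syn carbopalladation and syn β-hydride elimination give the E-stilbene, and aryl pivalates are inert to the palladium catalyst.

Step 10
Reactants: 15 the E-stilbene from step 9
Product: 16 (2R,3R)-3-[3,5-bis(pivaloyloxy)phenyl]-2-[4-(pivaloyloxy)phenyl]-5-{(2R,3R)-3-[4-(pivaloyloxy)phenyl]oxiran-2-yl}-2,3-dihydrobenzofuran-7-yl pivalate
Conditions: Shi ketone (D-fructose-derived, 30 mol %), Oxone (2KHSO5·KHSO4·K2SO4), K2CO3, Bu4NHSO4, MeCN/DMM/aq. Na2B4O7–Na2EDTA buffer (pH 10.5), 0 °C; filtration over Et3N-deactivated silica, used promptly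
Reagents that add atoms: potassium peroxymonosulfate, [K+].[O-]S(=O)(=O)OO
Why: Shi asymmetric epoxidation; the chiral dioxirane transfers oxygen stereospecifically through a spiro transition state to one face of the E-alkene, which should give the (R,R) trans epoxide under reagent control, the ring B centres being remote.

Step 11
Reactants: 17 2,6-dibromohydroquinone
Product: 21 2-bromo-4-hydroxy-6-(trimethylsilyl)phenyl trifluoromethanesulfonate, via bis(trimethylsilyl) ether 18 (not isolated), via lithium phenoxide 19 (not isolated), via silyloxy aryl triflate 20 (not isolated)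
Conditions: HMDS, 80 °C, evaporate; n-BuLi (1.05 equiv), THF, −78 °C; Tf2O (1.1 equiv), −78 → 0 °C; then MeOH, citric acid (cat.), rt
Reagents that add atoms: hexamethyldisilazane, C[Si](C)(C)N[Si](C)(C)C; trifluoromethanesulfonic anhydride, O=S(=O)(C(F)(F)F)OS(=O)(=O)C(F)(F)F
Why: O-silylation, bromine–lithium exchange, retro-Brook 1,3 O→C silyl shift and triflation of the phenoxide are the standard route to ortho-silylaryl triflates; the two bromines are equivalent, so one regioisomer forms, and the remote O–SiMe3 group is cleaved in the methanolic work-up.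

Step 12
Reactants: 21 2-bromo-4-hydroxy-6-(trimethylsilyl)phenyl trifluoromethanesulfonate
Product: 22 2-bromo-4-(pivaloyloxy)-6-(trimethylsilyl)phenyl trifluoromethanesulfonate
Conditions: PivCl, Et3N, DMAP (cat.), CH2Cl2, 0 °C
Reagents that add atoms: pivaloyl chloride, CC(C)(C)C(Cl)=O
Why: DMAP-catalysed acylation of the free phenol, which puts the later C6 oxygen in the same protected form as all the others.

Step 13
Reactants: 16 the (R,R)-epoxide from step 10; 22 2-bromo-4-(pivaloyloxy)-6-(trimethylsilyl)phenyl trifluoromethanesulfonate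
Product: 25 (2S,3S)-4-bromo-3-{(2R,3R)-3-[3,5-bis(pivaloyloxy)phenyl]-7-(pivaloyloxy)-2-[4-(pivaloyloxy)phenyl]-2,3-dihydrobenzofuran-5-yl}-2-[4-(pivaloyloxy)phenyl]-2,3-dihydrobenzofuran-6-yl pivalate, via 3-bromo-5-(pivaloyloxy)benzyne 23 (not isolated), via ring-opened zwitterion 24 (not isolated)
Conditions: CsF (6 equiv), MeCN/PhMe (1:1), 4 Å MS, 40 °C; 22 (2.5 equiv) added over 6 h
Reagents that add atoms: none
Why: Proposed new method: fluoride converts 22 into aryne 23 (1,2-elimination of an ortho-silylaryl triflate); the epoxide oxygen of 16 adds to the aryne carbon remote from bromine (the later C7a), the O-aryl oxonium opens at the carbon benzylic to the ring B benzo ring to give zwitterion 24, and the aryl anion at C3a collapses on that cation to form C3–C3a. The closest known reaction type is the insertion of arynes into the benzylic C–O bond of styrene oxide to give 2,3-dihydrobenzofurans (aryne σ-bond insertion); a 1,2-diaryl epoxide, a 3-haloaryne and the stereochemical course lie outside that precedent. The furan ring of ring A closes by 5-exo-trig attack of the C3a anion on the cationic C3, in all a formal (3+2) annulation of the O1–C2–C3 unit across C7a≡C3a. C2 never loses its bond to oxygen and keeps the configuration set in step 10 (R in 16, S in 25 only through a change of CIP ranks); C3 is set in the ring closure trans to the C2 aryl group, because both direct ion-pair collapse on the face the oxygen left (retention from the trans epoxide) and closure of a rotated cation under steric control lead to the trans ring. The step needs O-attack at C7a and not C3a, secured by the C4 bromine (aryne distortion places the anion next to C–Br; the bromine is also the handle for step 14). It also needs cleavage of the C3–O and not the C2–O bond, secured by the para-alkoxy ring B aryl group against the pivalate-deactivated C2 aryl group, and capture of the aryne by the epoxide oxygen and not by the ester carbonyls, which arynes normally leave alone.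

Step 14
Reactants: 25 the 4-bromide from step 13; 14 4-vinylphenyl pivalate
Product: 26 (2S,3S)-3-{(2R,3R)-3-[3,5-bis(pivaloyloxy)phenyl]-7-(pivaloyloxy)-2-[4-(pivaloyloxy)phenyl]-2,3-dihydrobenzofuran-5-yl}-2-[4-(pivaloyloxy)phenyl]-4-{(E)-2-[4-(pivaloyloxy)phenyl]ethenyl}-2,3-dihydrobenzofuran-6-yl pivalate
Conditions: Pd2(dba)3 (5 mol %), [HP(t-Bu)3]BF4 (20 mol %), Cy2NMe, 1,4-dioxane, 100 °C
Reagents that add atoms: none
Why: Mizoroki–Heck reaction of the ortho-substituted aryl bromide under bulky trialkylphosphine catalysis should give the E-styryl group at C4 without touching the benzylic stereocentres.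

Step 15
Reactants: 26 the heptapivalate from step 14
Product: 27 (2S,3S)-3-[(2R,3R)-3-(3,5-dihydroxyphenyl)-7-hydroxy-2-(4-hydroxyphenyl)-2,3-dihydrobenzofuran-5-yl]-2-(4-hydroxyphenyl)-4-[(E)-2-(4-hydroxyphenyl)ethenyl]-2,3-dihydrobenzofuran-6-ol (CNP0172909.1)
Conditions: K2CO3, MeOH/THF (degassed, Ar), 25 → 40 °C; then AcOH; reverse-phase chromatography
Reagents that add atoms: none
Why: base-catalysed transesterification (methanolysis) of the seven aryl pivalates frees all phenols without acid, so neither the stilbene nor the trans dihydrofuran rings are put at risk.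

**Compound list**

1 | 5-bromo-2-hydroxy-3-methoxybenzaldehyde | O=Cc1cc(Br)cc(OC)c1O | starting material
2 | 4-methoxybenzyl chloride | COc1ccc(CCl)cc1 | starting material
3 | 5-bromo-3-methoxy-2-[(4-methoxybenzyl)oxy]benzaldehyde | O=Cc1cc(Br)cc(OC)c1OCc1ccc(OC)cc1 | intermediate
4 | 3,5-dimethoxyphenylmagnesium chloride | COc1cc(OC)cc([Mg]Cl)c1 | starting material
5 | (±)-{5-bromo-3-methoxy-2-[(4-methoxybenzyl)oxy]phenyl}(3,5-dimethoxyphenyl)methanol | OC(c1cc(OC)cc(OC)c1)c1cc(Br)cc(OC)c1OCc1ccc(OC)cc1 | intermediate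
6 | {5-bromo-3-methoxy-2-[(4-methoxybenzyl)oxy]phenyl}(3,5-dimethoxyphenyl)methanone | O=C(c1cc(OC)cc(OC)c1)c1cc(Br)cc(OC)c1OCc1ccc(OC)cc1 | intermediate
7 | hydrazone of 6 (E/Z mixture) | NN=C(c1cc(OC)cc(OC)c1)c1cc(Br)cc(OC)c1OCc1ccc(OC)cc1 | intermediate
8 | {5-bromo-3-methoxy-2-[(4-methoxybenzyl)oxy]phenyl}(3,5-dimethoxyphenyl)diazomethane | [N-]=[N+]=C(c1cc(OC)cc(OC)c1)c1cc(Br)cc(OC)c1OCc1ccc(OC)cc1 | intermediate
9 | (2S,3R)-5-bromo-3-(3,5-dimethoxyphenyl)-7-methoxy-2-(4-methoxyphenyl)-2,3-dihydrobenzofuran (cis) | Brc1cc(OC)c2c(c1)[C@@H](c1cc(OC)cc(OC)c1)[C@@H](c1ccc(OC)cc1)O2 | intermediate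
10 | 5-[(2R,3R)-5-bromo-7-hydroxy-2-(4-hydroxyphenyl)-2,3-dihydrobenzofuran-3-yl]benzene-1,3-diol (trans) | Brc1cc(O)c2c(c1)[C@@H](c1cc(O)cc(O)c1)[C@H](c1ccc(O)cc1)O2 | intermediate
11 | (2R,3R)-5-bromo-3-[3,5-bis(pivaloyloxy)phenyl]-2-[4-(pivaloyloxy)phenyl]-2,3-dihydrobenzofuran-7-yl pivalate | Brc1cc(OC(=O)C(C)(C)C)c2c(c1)[C@@H](c1cc(OC(=O)C(C)(C)C)cc(OC(=O)C(C)(C)C)c1)[C@H](c1ccc(OC(=O)C(C)(C)C)cc1)O2 | intermediate
12 | 4-acetoxystyrene | CC(=O)Oc1ccc(C=C)cc1 | starting material
13 | potassium 4-vinylphenoxide | [K+].[O-]c1ccc(C=C)cc1 | intermediate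
14 | 4-vinylphenyl pivalate | C=Cc1ccc(OC(=O)C(C)(C)C)cc1 | intermediate
15 | (2R,3R)-3-[3,5-bis(pivaloyloxy)phenyl]-2-[4-(pivaloyloxy)phenyl]-5-{(E)-2-[4-(pivaloyloxy)phenyl]ethenyl}-2,3-dihydrobenzofuran-7-yl pivalate | CC(C)(C)C(=O)Oc1ccc(/C=C/c2cc(OC(=O)C(C)(C)C)c3c(c2)[C@@H](c2cc(OC(=O)C(C)(C)C)cc(OC(=O)C(C)(C)C)c2)[C@H](c2ccc(OC(=O)C(C)(C)C)cc2)O3)cc1 | intermediate
16 | (2R,3R)-3-[3,5-bis(pivaloyloxy)phenyl]-2-[4-(pivaloyloxy)phenyl]-5-{(2R,3R)-3-[4-(pivaloyloxy)phenyl]oxiran-2-yl}-2,3-dihydrobenzofuran-7-yl pivalate | O1[C@H](c2cc(OC(=O)C(C)(C)C)c3c(c2)[C@@H](c2cc(OC(=O)C(C)(C)C)cc(OC(=O)C(C)(C)C)c2)[C@H](c2ccc(OC(=O)C(C)(C)C)cc2)O3)[C@H]1c1ccc(OC(=O)C(C)(C)C)cc1 | intermediate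
17 | 2,6-dibromohydroquinone (2,6-dibromobenzene-1,4-diol) | Oc1cc(Br)c(O)c(Br)c1 | starting material
18 | 1,3-dibromo-2,5-bis(trimethylsilyloxy)benzene | C[Si](C)(C)Oc1cc(Br)c(O[Si](C)(C)C)c(Br)c1 | intermediate
19 | lithium 2-bromo-6-(trimethylsilyl)-4-(trimethylsilyloxy)phenoxide | [Li+].[O-]c1c(Br)cc(O[Si](C)(C)C)cc1[Si](C)(C)C | intermediate
20 | 2-bromo-6-(trimethylsilyl)-4-(trimethylsilyloxy)phenyl trifluoromethanesulfonate | C[Si](C)(C)Oc1cc(Br)c(OS(=O)(=O)C(F)(F)F)c([Si](C)(C)C)c1 | intermediate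
21 | 2-bromo-4-hydroxy-6-(trimethylsilyl)phenyl trifluoromethanesulfonate | Oc1cc(Br)c(OS(=O)(=O)C(F)(F)F)c([Si](C)(C)C)c1 | intermediate
22 | 2-bromo-4-(pivaloyloxy)-6-(trimethylsilyl)phenyl trifluoromethanesulfonate | CC(C)(C)C(=O)Oc1cc(Br)c(OS(=O)(=O)C(F)(F)F)c([Si](C)(C)C)c1 | intermediate
23 | 3-bromo-5-(pivaloyloxy)benzyne | BrC1=CC(OC(=O)C(C)(C)C)=CC#C1 | intermediate
24 | ring-opened zwitterion (aryl anion at the later C3a, benzylic cation at the later C3, C2 configured as in 25) | CC(C)(C)C(=O)Oc1ccc(cc1)[C@@H](Oc1cc(OC(=O)C(C)(C)C)cc(Br)[c-]1)[CH+]c1cc(OC(=O)C(C)(C)C)c2c(c1)[C@@H](c1cc(OC(=O)C(C)(C)C)cc(OC(=O)C(C)(C)C)c1)[C@H](c1ccc(OC(=O)C(C)(C)C)cc1)O2 | intermediate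
25 | (2S,3S)-4-bromo-3-{(2R,3R)-3-[3,5-bis(pivaloyloxy)phenyl]-7-(pivaloyloxy)-2-[4-(pivaloyloxy)phenyl]-2,3-dihydrobenzofuran-5-yl}-2-[4-(pivaloyloxy)phenyl]-2,3-dihydrobenzofuran-6-yl pivalate | Brc1cc(OC(=O)C(C)(C)C)cc2c1[C@H](c1cc(OC(=O)C(C)(C)C)c3c(c1)[C@@H](c1cc(OC(=O)C(C)(C)C)cc(OC(=O)C(C)(C)C)c1)[C@H](c1ccc(OC(=O)C(C)(C)C)cc1)O3)[C@@H](c1ccc(OC(=O)C(C)(C)C)cc1)O2 | intermediate
26 | heptapivalate of the target: (2S,3S)-3-{(2R,3R)-3-[3,5-bis(pivaloyloxy)phenyl]-7-(pivaloyloxy)-2-[4-(pivaloyloxy)phenyl]-2,3-dihydrobenzofuran-5-yl}-2-[4-(pivaloyloxy)phenyl]-4-{(E)-2-[4-(pivaloyloxy)phenyl]ethenyl}-2,3-dihydrobenzofuran-6-yl pivalate | CC(C)(C)C(=O)Oc1ccc(/C=C/c2cc(OC(=O)C(C)(C)C)cc3c2[C@H](c2cc(OC(=O)C(C)(C)C)c4c(c2)[C@@H](c2cc(OC(=O)C(C)(C)C)cc(OC(=O)C(C)(C)C)c2)[C@H](c2ccc(OC(=O)C(C)(C)C)cc2)O4)[C@@H](c2ccc(OC(=O)C(C)(C)C)cc2)O3)cc1 | intermediate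
27 | (2S,3S)-3-[(2R,3R)-3-(3,5-dihydroxyphenyl)-7-hydroxy-2-(4-hydroxyphenyl)-2,3-dihydrobenzofuran-5-yl]-2-(4-hydroxyphenyl)-4-[(E)-2-(4-hydroxyphenyl)ethenyl]-2,3-dihydrobenzofuran-6-ol (CNP0172909.1) | Oc1ccc(/C=C/c2cc(O)cc3c2[C@H](c2cc(O)c4c(c2)[C@@H](c2cc(O)cc(O)c2)[C@H](c2ccc(O)cc2)O4)[C@@H](c2ccc(O)cc2)O3)cc1 | target

**Step count and risks**

Total step count: 15. Longest linear sequence: 12 steps (steps 1–7, 9, 10, 13, 14, 15).

Steps most likely to fail:

1. Step 13 (Proposed new method). What may go wrong: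
   - slow capture of the aryne by the weakly nucleophilic epoxide oxygen, so that the aryne is lost to side reactions;
   - loss of bromide from, or protonation of, the aryl anion before the C–C bond closes;
   - unselective C–O cleavage, or closure on the wrong face at C3.

   Fallback (known chemistry, a second rhodium-carbene C–H insertion builds ring A; it sets out from 9 and comes back at 25): commercial 2-bromo-6-hydroxy-4-methoxybenzaldehyde is alkylated with 2 (K2CO3, DMF) to 2-bromo-4-methoxy-6-[(4-methoxybenzyl)oxy]benzaldehyde F1. Bromine–lithium exchange on 9 (n-BuLi, THF, −78 °C) and addition to F1 gives the diaryl carbinol F2, MnO2 gives the diaryl ketone F3, and hydrazine (AcOH, n-BuOH, heat) gives the hydrazone F4. MnO2 and then Rh2(S-PTAD)4 give, by insertion into the benzylic ether C–H, the bis(dihydrobenzofuran) hexamethyl ether F5 with C3 of ring A set by the catalyst. BBr3 cleaves the six methyl ethers and brings C2 and C2′ to trans, giving the hexaphenol F6, and PivCl/Et3N/DMAP converts it into 25.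

2. Step 5. What may go wrong: low or reversed enantioinduction because the extra ortho-methoxy group changes the carbene conformation, or loss of the diazo compound to azine formation and carbene dimerisation.

   Fallback (trans-selective (4+1) annulation of an ortho-quinone methide with a sulfur ylide, then resolution; it sets out from 1, 2 and 4 and comes back at 10): 1 with two equivalents of 4 gives 4-bromo-2-[(3,5-dimethoxyphenyl)(hydroxy)methyl]-6-methoxyphenol F7. Sodium p-toluenesulfinate in aqueous HCO2H gives the sulfone 4-bromo-2-[(3,5-dimethoxyphenyl)(tosyl)methyl]-6-methoxyphenol F8. 2 and dimethyl sulfide give (4-methoxybenzyl)dimethylsulfonium chloride F9. F8 and F9 with Cs2CO3 in CH2Cl2 generate the ortho-quinone methide and the ylide, which should combine to the racemic trans dihydrobenzofuran; preparative chiral SFC gives (2R,3R)-5-bromo-3-(3,5-dimethoxyphenyl)-7-methoxy-2-(4-methoxyphenyl)-2,3-dihydrobenzofuran F10. BBr3 then only has to demethylate, giving 10.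

3. Step 14. What may go wrong: slow oxidative addition and alkene insertion at the C4–Br bond, which is crowded by the C3 substituent, with hydrodebromination taking over.

   Fallback (Suzuki–Miyaura coupling in place of carbopalladation; it sets out from 25 and 14 and comes back at 26): cross-metathesis of 14 with vinylboronic acid pinacol ester (second-generation Grubbs catalyst, RuCl2(H2IMes)(PCy3)(=CHPh), CH2Cl2, 40 °C) gives (E)-4-[2-(4,4,5,5-tetramethyl-1,3,2-dioxaborolan-2-yl)ethenyl]phenyl pivalate F11. F11 is coupled with 25 (Pd(OAc)2, SPhos, K3PO4, PhMe/H2O, 80 °C) to give 26; partial loss of pivalates here would not matter, since step 15 removes them all.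

**Further compounds**

F1 | step 13 | 2-bromo-4-methoxy-6-[(4-methoxybenzyl)oxy]benzaldehyde | O=Cc1c(Br)cc(OC)cc1OCc1ccc(OC)cc1
F2 | step 13 | {2-bromo-4-methoxy-6-[(4-methoxybenzyl)oxy]phenyl}[(2S,3R)-3-(3,5-dimethoxyphenyl)-7-methoxy-2-(4-methoxyphenyl)-2,3-dihydrobenzofuran-5-yl]methanol (carbinol epimers) | OC(c1cc(OC)c2c(c1)[C@@H](c1cc(OC)cc(OC)c1)[C@@H](c1ccc(OC)cc1)O2)c1c(Br)cc(OC)cc1OCc1ccc(OC)cc1
F3 | step 13 | {2-bromo-4-methoxy-6-[(4-methoxybenzyl)oxy]phenyl}[(2S,3R)-3-(3,5-dimethoxyphenyl)-7-methoxy-2-(4-methoxyphenyl)-2,3-dihydrobenzofuran-5-yl]methanone | O=C(c1cc(OC)c2c(c1)[C@@H](c1cc(OC)cc(OC)c1)[C@@H](c1ccc(OC)cc1)O2)c1c(Br)cc(OC)cc1OCc1ccc(OC)cc1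
F4 | step 13 | hydrazone of F3 | NN=C(c1cc(OC)c2c(c1)[C@@H](c1cc(OC)cc(OC)c1)[C@@H](c1ccc(OC)cc1)O2)c1c(Br)cc(OC)cc1OCc1ccc(OC)cc1
F5 | step 13 | (2R,3S)-4-bromo-3-[(2S,3R)-3-(3,5-dimethoxyphenyl)-7-methoxy-2-(4-methoxyphenyl)-2,3-dihydrobenzofuran-5-yl]-6-methoxy-2-(4-methoxyphenyl)-2,3-dihydrobenzofuran | Brc1cc(OC)cc2c1[C@H](c1cc(OC)c3c(c1)[C@@H](c1cc(OC)cc(OC)c1)[C@@H](c1ccc(OC)cc1)O3)[C@H](c1ccc(OC)cc1)O2
F6 | step 13 | (2S,3S)-4-bromo-3-[(2R,3R)-3-(3,5-dihydroxyphenyl)-7-hydroxy-2-(4-hydroxyphenyl)-2,3-dihydrobenzofuran-5-yl]-2-(4-hydroxyphenyl)-2,3-dihydrobenzofuran-6-ol | Brc1cc(O)cc2c1[C@H](c1cc(O)c3c(c1)[C@@H](c1cc(O)cc(O)c1)[C@H](c1ccc(O)cc1)O3)[C@@H](c1ccc(O)cc1)O2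
F7 | step 5 | 4-bromo-2-[(3,5-dimethoxyphenyl)(hydroxy)methyl]-6-methoxyphenol (racemic) | OC(c1cc(OC)cc(OC)c1)c1cc(Br)cc(OC)c1O
F8 | step 5 | 4-bromo-2-[(3,5-dimethoxyphenyl)(tosyl)methyl]-6-methoxyphenol (racemic) | Cc1ccc(cc1)S(=O)(=O)C(c1cc(OC)cc(OC)c1)c1cc(Br)cc(OC)c1O
F9 | step 5 | (4-methoxybenzyl)dimethylsulfonium chloride | C[S+](C)Cc1ccc(OC)cc1.[Cl-]
F10 | step 5 | (2R,3R)-5-bromo-3-(3,5-dimethoxyphenyl)-7-methoxy-2-(4-methoxyphenyl)-2,3-dihydrobenzofuran (trans; formed as the racemate, then resolved) | Brc1cc(OC)c2c(c1)[C@@H](c1cc(OC)cc(OC)c1)[C@H](c1ccc(OC)cc1)O2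
F11 | step 14 | (E)-4-[2-(4,4,5,5-tetramethyl-1,3,2-dioxaborolan-2-yl)ethenyl]phenyl pivalate | CC(C)(C)C(=O)Oc1ccc(/C=C/B2OC(C)(C)C(C)(C)O2)cc1
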